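The butane chain (C1 on the guaiacyl ring, C4 on the syringyl ring) is cut at C1–C2 and C3–C4: the C2–C3 unit with its two methyl groups maps atom for atom onto but-2-yne, and the benzylic carbons on either side can come from an aryl aldehyde and a benzylmetal. One nickel-catalysed three-component union of the alkyne, O-benzylvanillin and a syringyl-type benzylzinc chloride forms both bonds by syn addition and gives an acyclic (Z)-tetrasubstituted allylic alcohol with an (S)-carbinol; its precursors are simply the three unlinked pieces. The temporary C1 hydroxyl then directs a syn hydrogenation that sets C2 and C3 together, and one hydrogenolysis removes that hydroxyl and both benzyl ethers.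

Key step: step 5

Remark: the C1–C4 numbering above is used throughout; L*·HBF4 is a C2-symmetric chiral 4,5-diphenyl-4,5-dihydroimidazolium tetrafluoroborate with a 2-cyclohexyl-6-methylphenyl group on each nitrogen, and because its sense of induction cannot be predicted safely here, the antipode that gives the (S)-alcohol 10 is assumed to be picked after a first test.

Step 1
Reactants: 1 syringaldehyde (4-hydroxy-3,5-dimethoxybenzaldehyde)
Product: 2 4-(benzyloxy)-3,5-dimethoxybenzaldehyde
Conditions: BnBr, K2CO3, DMF, 60 °C
Reagents that add atoms: benzyl bromide, BrCc1ccccc1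
Why: Williamson ether synthesis: the phenoxide formed with K2CO3 displaces bromide from benzyl bromide (SN2), and the non-enolisable aldehyde is inert to the mild base.

Step 2
Reactants: 2 4-(benzyloxy)-3,5-dimethoxybenzaldehyde
Product: 3 [4-(benzyloxy)-3,5-dimethoxyphenyl]methanol
Conditions: NaBH4, MeOH/THF, 0 °C
Reagents that add atoms: none
Why: Borohydride reduction of an aromatic aldehyde to the benzylic alcohol is chemoselective and leaves the aryl ethers untouched.

Step 3
Reactants: 3 [4-(benzyloxy)-3,5-dimethoxyphenyl]methanol
Product: 4 2-(benzyloxy)-5-(chloromethyl)-1,3-dimethoxybenzene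
Conditions: SOCl2, CH2Cl2, 0 °C to rt; crude used at once
Reagents that add atoms: thionyl chloride, O=S(Cl)Cl
Why: Deoxychlorination with SOCl2 converts the electron-rich benzylic alcohol into its chloride at low temperature with loss of SO2 and HCl, conditions the aryl benzyl ether should tolerate.

Step 4
Reactants: 4 2-(benzyloxy)-5-(chloromethyl)-1,3-dimethoxybenzene
Product: 5 [4-(benzyloxy)-3,5-dimethoxybenzyl]zinc chloride (LiCl-solvated THF solution)
Conditions: Zn dust (2 equiv), LiCl (1.5 equiv), THF, 25 °C, slow addition of 4
Reagents that add atoms: zinc, [Zn]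
Why: Direct LiCl-promoted insertion of zinc metal into a benzylic C–Cl bond gives a soluble benzylzinc chloride that tolerates aryl ethers, and keeping the chloride dilute holds Wurtz-type homocoupling down.

Step 5
Reactants: 5 [4-(benzyloxy)-3,5-dimethoxybenzyl]zinc chloride; 6 but-2-yne; 7 4-(benzyloxy)-3-methoxybenzaldehyde
Product: 10 (1S,2Z)-1-[4-(benzyloxy)-3-methoxyphenyl]-4-[4-(benzyloxy)-3,5-dimethoxyphenyl]-2,3-dimethylbut-2-en-1-ol, via oxanickelacyclopentene 8 (not isolated), via chlorozinc alkoxide 9 (not isolated)
Conditions: Ni(cod)2 (10 mol %), L*·HBF4 (10 mol %), KOtBu (10 mol %), 6 (4 equiv), toluene/THF, 0 °C, 5 (1.5 equiv) added over 3 h; then H2O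
Reagents that add atoms: none
Why: Proposed new method: the closest known reaction type is the nickel-catalysed alkylative three-component coupling of an alkyne, an aldehyde and an organozinc (methyl or alkyl transfer, also with chiral ligands); new here are benzyl transfer from a benzylzinc chloride and enantiocontrol by a chiral carbene with but-2-yne. Zerovalent nickel binds 6 and 7 and undergoes oxidative cyclisation to the oxanickelacyclopentene 8 (divalent nickel), forming C1–C2; benzyl then passes from zinc to nickel as oxygen passes to zinc, and C–C reductive elimination forms C3–C4 with retention at the alkenyl carbon to give 9, which water converts into 10. No ring is closed in the product, the five-membered metallacycle being transient. The one new stereocentre, C1, is set in the cyclisation, where the chiral carbene on nickel selects the aldehyde face; the Z geometry with C1 and C4 cis follows from the syn addition that the metallacycle enforces. The step needs chemoselectivity against uncatalysed addition of 5 to the aldehyde, which slow addition of 5 at 0 °C to an electron-rich, sluggish aldehyde in the presence of excess alkyne should secure; as the benzyl group lacks beta-hydrogens the hydride pathway to a reductive coupling product is closed, and a symmetrical alkyne makes regiochemistry moot.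

Step 6
Reactants: 10 (1S,2Z)-1-[4-(benzyloxy)-3-methoxyphenyl]-4-[4-(benzyloxy)-3,5-dimethoxyphenyl]-2,3-dimethylbut-2-en-1-ol
Product: 11 (1R,2R,3R)-1-[4-(benzyloxy)-3-methoxyphenyl]-4-[4-(benzyloxy)-3,5-dimethoxyphenyl]-2,3-dimethylbutan-1-ol
Conditions: [Ir(cod)(PCy3)(py)]PF6 (5–10 mol %), H2 (1 atm), CH2Cl2, 0 °C to rt
Reagents that add atoms: none
Why: Hydroxyl-directed homogeneous hydrogenation: allylic 1,3-strain against the cis C4 methylene keeps the C1 hydrogen in the alkene plane, so the iridium bound to the (S)-configured hydroxyl should add H2 syn to the one face on which that hydroxyl lies, which sets C2 and C3 together, their relative configuration following from the cis placement of C1 and C4.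

Step 7
Reactants: 11 (1R,2R,3R)-1-[4-(benzyloxy)-3-methoxyphenyl]-4-[4-(benzyloxy)-3,5-dimethoxyphenyl]-2,3-dimethylbutan-1-ol
Product: 13 4-[(2R,3S)-4-(4-hydroxy-3-methoxyphenyl)-2,3-dimethylbutyl]-2,6-dimethoxyphenol, via triol 12 (not isolated)
Conditions: H2 (3 bar), Pd(OH)2/C, EtOH/AcOH (10:1), rt
Reagents that add atoms: none
Why: Palladium-catalysed hydrogenolysis should cleave both aryl benzyl ethers and then the electron-rich para-hydroxybenzylic C–O bond of 12 directly on the metal, a process that does not touch the C2 and C3 stereocentres.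

Compound list
1 | syringaldehyde (4-hydroxy-3,5-dimethoxybenzaldehyde) | COc1cc(C=O)cc(OC)c1O | starting material
2 | 4-(benzyloxy)-3,5-dimethoxybenzaldehyde | COc1cc(C=O)cc(OC)c1OCc1ccccc1 | intermediate
3 | [4-(benzyloxy)-3,5-dimethoxyphenyl]methanol | COc1cc(CO)cc(OC)c1OCc1ccccc1 | intermediate
4 | 2-(benzyloxy)-5-(chloromethyl)-1,3-dimethoxybenzene | COc1cc(CCl)cc(OC)c1OCc1ccccc1 | intermediate
5 | [4-(benzyloxy)-3,5-dimethoxybenzyl]zinc chloride | COc1cc(C[Zn]Cl)cc(OC)c1OCc1ccccc1 | intermediate
6 | but-2-yne | CC#CC | starting material
7 | 4-(benzyloxy)-3-methoxybenzaldehyde (O-benzylvanillin) | COc1cc(C=O)ccc1OCc1ccccc1 | starting material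
8 | oxanickelacyclopentene: five-membered ring Ni–O–C1–C2=C3, (S) at C1, carbene ligand on nickel not drawn | CC1=C(C)[C@H](c2ccc(OCc3ccccc3)c(OC)c2)O[Ni]1 | intermediate
9 | chlorozinc alkoxide of 10 | Cl[Zn]O[C@@H](c1ccc(OCc2ccccc2)c(OC)c1)/C(C)=C(C)\Cc1cc(OC)c(OCc2ccccc2)c(OC)c1 | intermediate
10 | (1S,2Z)-1-[4-(benzyloxy)-3-methoxyphenyl]-4-[4-(benzyloxy)-3,5-dimethoxyphenyl]-2,3-dimethylbut-2-en-1-ol | O[C@@H](c1ccc(OCc2ccccc2)c(OC)c1)/C(C)=C(C)\Cc1cc(OC)c(OCc2ccccc2)c(OC)c1 | intermediate
11 | (1R,2R,3R)-1-[4-(benzyloxy)-3-methoxyphenyl]-4-[4-(benzyloxy)-3,5-dimethoxyphenyl]-2,3-dimethylbutan-1-ol (C1 unchanged in space; its descriptor switches from S to R only through the priority rules) | O[C@@H](c1ccc(OCc2ccccc2)c(OC)c1)[C@H](C)[C@H](C)Cc1cc(OC)c(OCc2ccccc2)c(OC)c1 | intermediate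
12 | (1R,2R,3R)-1-(4-hydroxy-3-methoxyphenyl)-4-(4-hydroxy-3,5-dimethoxyphenyl)-2,3-dimethylbutan-1-ol | O[C@@H](c1ccc(O)c(OC)c1)[C@H](C)[C@H](C)Cc1cc(OC)c(O)c(OC)c1 | intermediate
13 | 4-[(2R,3S)-4-(4-hydroxy-3-methoxyphenyl)-2,3-dimethylbutyl]-2,6-dimethoxyphenol (C2 is S and C3 is R in the C1–C4 numbering) | COc1cc(C[C@H](C)[C@H](C)Cc2cc(OC)c(O)c(OC)c2)ccc1O | target

Total step count: 7
Longest linear sequence: 7 steps (1 to 13; 6 and 7 are bought and enter at step 5)

Steps most likely to fail

Step 5. The benzylzinc may add directly to the aldehyde faster than the nickel cycle turns over, the alkyne may oligomerise on nickel, or the enantioface selection may be weak. The fallback uses known reactions only, sets out from 6 and 7 and comes back at 10. But-2-yne 6 is treated with Ti(OiPr)4 and iPrMgCl (2 equiv) in Et2O at −78 to −50 °C and then with aldehyde 7, which should give the oxatitanacyclopentene F1 (not isolated). Iodine followed by water should cleave its titanium–carbon bond with retention to the racemic (Z)-iodo allylic alcohol F2. Negishi coupling of F2 with the benzylzinc 5 (PdCl2(dppf), THF, 50 °C) should replace iodine with retention and give the racemic (Z)-allylic alcohol F3. MnO2 in CH2Cl2 should oxidise F3 to the (Z)-enone F4. CBS reduction of F4 (2-methyl-CBS-oxazaborolidine, BH3·SMe2, toluene, −20 °C, catalyst antipode chosen so that the S alcohol results) then returns to 10.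

Step 6. Acidic iridium hydride species may ionise the benzylic and allylic alcohol (racemisation, transposition or elimination), the allylic alcohol may isomerise to the ketone, or the face selectivity on the acyclic tetrasubstituted alkene may be insufficient. The fallback sets out from 10 and comes back at 11 and changes the source of stereocontrol from the substrate alone to substrate plus catalyst. Compound 10 is hydrogenated with a chiral cationic iridium phosphine–oxazoline catalyst, [Ir(cod)(L)]B[3,5-(CF3)2C6H3]4 with L = (S)- or (R)-4-tert-butyl-2-[2-(diphenylphosphanyl)phenyl]-4,5-dihydro-1,3-oxazole, at 50 bar H2 in CH2Cl2. The ligand antipode is taken that reinforces the face already favoured by the hydroxyl group, and the weakly coordinating counter-ion keeps the catalyst active at low loading. No new compound is formed on the way.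

Step 7. Acid-assisted ionisation at C1 may cause dehydration and re-addition of hydrogen (loss of configuration at C2) or ring closure onto the syringyl ring, or the C1–O bond may be cut only partly. The fallback sets out from 11 and comes back at 13. Acetylation of 11 (Ac2O, pyridine, DMAP, CH2Cl2) gives the benzylic acetate F5. Hydrogenolysis of F5 under neutral conditions (H2, 10% Pd/C, EtOAc, rt) should cut the activated benzylic C–O bond and both benzyl ethers on the metal without any cationic intermediate and give 13.

Further compounds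
F1 | step 5 | oxatitanacyclopentene: five-membered ring Ti–O–C1–C2=C3 with two isopropoxy groups on titanium, racemic | CC1=C(C)C(c2ccc(OCc3ccccc3)c(OC)c2)O[Ti]1(OC(C)C)OC(C)C
F2 | step 5 | racemic (Z)-1-[4-(benzyloxy)-3-methoxyphenyl]-3-iodo-2-methylbut-2-en-1-ol | OC(c1ccc(OCc2ccccc2)c(OC)c1)/C(C)=C(C)\I
F3 | step 5 | racemic (Z)-1-[4-(benzyloxy)-3-methoxyphenyl]-4-[4-(benzyloxy)-3,5-dimethoxyphenyl]-2,3-dimethylbut-2-en-1-ol | OC(c1ccc(OCc2ccccc2)c(OC)c1)/C(C)=C(C)\Cc1cc(OC)c(OCc2ccccc2)c(OC)c1
F4 | step 5 | (Z)-1-[4-(benzyloxy)-3-methoxyphenyl]-4-[4-(benzyloxy)-3,5-dimethoxyphenyl]-2,3-dimethylbut-2-en-1-one | O=C(c1ccc(OCc2ccccc2)c(OC)c1)/C(C)=C(C)\Cc1cc(OC)c(OCc2ccccc2)c(OC)c1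
F0 | step 6 | none | none
F5 | step 7 | (1R,2R,3R)-1-[4-(benzyloxy)-3-methoxyphenyl]-4-[4-(benzyloxy)-3,5-dimethoxyphenyl]-2,3-dimethylbutyl acetate | CC(=O)O[C@@H](c1ccc(OCc2ccccc2)c(OC)c1)[C@H](C)[C@H](C)Cc1cc(OC)c(OCc2ccccc2)c(OC)c1
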